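The readings come from a simulation from invented constants; scatter was added.

The ratio I watch in these flasks is c(Z) over the whole charge of J. Here are the runs so far and the two new flasks.

| flask | G | J | temperature | remark | time |
|---|---|---|---|---|---|
| teal | 0.41 M | 0.11 M (fed, over 2.5 d) | −5 °C | run made earlier |  |
| green | 0.41 M | 0.47 M (fed, over 2.5 d) | 6 °C | run made earlier |  |
| theta | 0.41 M | 0.410 M (fed, over 2.5 d) |  | at −10 °C until 2.5 d, from then on at 10 °C | 5.0 d |
| eta | 0.41 M | 0.100 M (fed, over 2.5 d) |  | at 10 °C throughout | 5.0 d |

| run | time / d | Z / % |
|---|---|---|
| teal | 0.417 | 0.1 |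
| teal | 1.25 | 1.6 |
| teal | 2.50 | 2.7 |
| teal | 4.00 | 4.6 |
| teal | 5.00 | 3.4 |
| green | 0.208 | 0.7 |
| green | 0.417 | 2.0 |
| green | 0.625 | 3.2 |
| green | 1.04 | 5.7 |
| green | 2.50 | 12.7 |

(standard deviation of a reading: 0.3 percentage points)

- the numbers in the tables scatter by 0.3 percentage points (one standard deviation)

- which one finishes higher in amount of Z, in percent of the G charged ("neither" within 2 percentage points) (theta / eta / neither)
- amount of Z at the end, in percent of the G charged, theta
- amount of Z at the end, in percent of the G charged, eta

Eta looks nearly the same as teal: the same G, the same feed time, and 0.100 M of J against 0.11 M, though it runs warmer, at 10 °C against −5 °C. In eta the charge of J is a quarter of the G, and teal's proportion is close to that, so I take J as the limiting reagent in both. Teal reads 2.7% at the end of the feed. Its last two readings, 4.6% and 3.4%, differ by more than the scatter but show no further rise, so I take their mean as its plateau. That plateau gives a reading of 0.149 for what I call the Z yield on J, the moles of Z at the end per mole of J charged.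

Does warmth shift this ratio? At the end of the feed, teal stands at 0.101 and green, at 6 °C with 0.47 M of J, at 0.111. These two readings barely differ, but the two runs differ in the charge of J as well as in temperature, and teal's readings still rise after that point, so this is a hint and not a test of warmth. I carry the yield over unchanged as an assumption, provided 5.0 d is long enough for it to be reached as it was in teal.

Eta should then end at 3.64%. Theta is charged with J equal to G, the crossing at which I expect J to stop being the limiting reagent, so its figure is the less safe of my two. The same yield puts theta at 14.9%, which is 11 percentage points above eta and beyond the margin of 2 points, so I say theta.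

The forecast parts from this: with "J is nearly used up by 5 d" among its grounds for eta, it gives 21% for theta and 20% for eta, hence neither.

The flasks give 15.2% for theta and 3.04% for eta, so theta finishes higher.

    J → Q (k = 0.121 /h, Ea = 88.0 kJ/mol)
    G + Q → X (k = 0.644 /M/h, Ea = 74.0 kJ/mol)
    D + Q → Z (k = 0.125 /M/h, Ea = 77.0 kJ/mol)
    G ⇌ D (K = 0.979, k = 0.271 /h, Ea = 92.0 kJ/mol, ΔH = −12.0 kJ/mol)
    (constants at −10 °C)

At 5.00 d, J in eta stands at 0% of its charge while 45% of the charged G is still there. Put back into the ratio, the ends give a Z yield on J of 0.152 in theta and 0.124 in eta. A further flask, like theta but with 1.0 M of G, has 0.410 equiv of J to G; the yield of 0.149 puts it at 6.11%, and it ends at 6.35%.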